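- The number to watch is 15.0%: the solid reagent minus the protic impurity, over both substrates charged. I call it the reagent margin, the part of the racemate that can react if the impurity takes its whole charge of reagent, mole for mole, which I assume.

| setting | larch | cedar | oak | flask |
|---|---|---|---|---|
| left-handed substrate | 0.34 mM | 0.75 mM | 0.50 mM | 0.50 mM |
| right-handed substrate | 0.34 mM | 0.75 mM | 0.50 mM | 0.50 mM |
| protic impurity | 0.25 mM | 0.25 mM | 0.25 mM | 0.250 mM |
| solid reagent | 0.40 mM | 0.40 mM | 0.80 mM | 0.400 mM |
| free catalyst | 1 µM | 1 µM | 1 µM | 1.0 µM |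
| remark | run made earlier | run made earlier | run made earlier |  |
| time |  |  |  | 2.5 min |

| run | time / s | left-handed substrate / % | right-handed substrate / % | left-handed product / % |
|---|---|---|---|---|
| larch | 10.0 | 49.1 | 49.7 | 0.5 |
| larch | 25.0 | 47.6 | 50.1 | 2.7 |
| larch | 40.0 | 45.8 | 48.9 | 4.2 |
| larch | 60.0 | 43.6 | 49.5 | 6.2 |
| larch | 90.0 | 40.9 | 49.0 | 8.8 |
| cedar | 20.0 | 48.8 | 49.8 | 1.3 |
| cedar | 40.0 | 47.7 | 50.0 | 2.1 |
| cedar | 50.0 | 46.8 | 49.8 | 3.2 |
| cedar | 80.0 | 45.1 | 49.7 | 5.6 |
| cedar | 90.0 | 44.5 | 48.8 | 6.3 |
| oak | 10.0 | 49.6 | 50.4 | 0.6 |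
| oak | 15.0 | 49.3 | 50.0 | 0.7 |
| oak | 25.0 | 48.3 | 50.3 | 1.8 |
| oak | 50.0 | 45.6 | 49.4 | 4.0 |
| oak | 90.0 | 42.1 | 49.3 | 7.7 |

(each reading ± 0.3 percentage points)

- free catalyst is single-handed; left-handed substrate and right-handed substrate are mirror images of each other, charged as a racemate, each of them at the stated concentration
- as a solid, counted per litre of solution: solid reagent
- at the start none of the solid reagent is in solution
- an excess is below zero if the other one leads

- part of the left-handed substrate and right-handed substrate charged together that has reacted at 2.5 min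
- excess of left-handed product over right-handed product in the product at 2.5 min
- excess of right-handed substrate over left-handed substrate among what is left of the two at 2.5 min

- The margin is a ceiling, not a pace: at 90.0 s, oak has margin 55.0% and 7.7% left-handed product, less than larch with 8.8% on margin 22.1%.
- So I need a pace too. I carry oak's straight line, which has the same substrate charge, to 2.5 min and get 12.8% left-handed product.
- Adding a tenth for the right-handed side, a small correction, I commit to 14.1% reacted, just under the margin.
- The forecast says 12.6%, 82% and 11.8%, lower than mine, and holds that “The right-handed substrate loses about a tenth as much”.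
- The flask gives 10.9%, 81.1% and 9.92%, so the forecast stands nearer than my line.

    coupling partner + catalyst intermediate A → free catalyst + left-handed product (k = 13300 M⁻¹ s⁻¹)
    2 free catalyst → spent catalyst (k = 10800 M⁻¹ s⁻¹)
    coupling partner + catalyst intermediate B → free catalyst + right-handed product (k = 5410 M⁻¹ s⁻¹)
    free catalyst + left-handed substrate ⇌ catalyst intermediate A (K = 3300 M⁻¹, k = 1.11 × 10⁵ M⁻¹ s⁻¹)
    solid reagent ⇌ coupling partner, rate k5*(cs5 - [coupling partner]) while solid is left; crystals form when [coupling partner] > cs5 (solubility = 0.210 mM, k = 0.0929 s⁻¹)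
    coupling partner + protic impurity → quenched reagent (k = 150 M⁻¹ s⁻¹)
    free catalyst + right-handed substrate ⇌ catalyst intermediate B (K = 730 M⁻¹, k = 8.49 × 10⁵ M⁻¹ s⁻¹)

- In the flask, the half-life of the protic impurity by quenching is 0.58 min at 0.300 min, short against 2.5 min, and at 2.50 min quenched reagent stands at 0.231 mM with 0.0608 mM of coupling partner still free. At 25.0 min the flask holds 13.7% left-handed and 1.48% right-handed product, close to its margin, while the neighbour with 0.062 mM of impurity has margin 33.8% and has reacted 16.0% at 2.50 min, when its solid reagent stands at 0% and its dissolved coupling partner at 0.180 mM.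

The readings come from a simulation for an exercise; the scatter is artificial.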